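Assumption: compounds 1, 12 and 15 are bought. Epoxide 22 forms as a racemate, is written as one enantiomer, and loses both stereocentres in the same step.

## Analysis of the target

The target is a flavone: benzene ring A fused to the 4-pyranone ring C (O1, C2, C3, C4, C4a, C8a), with aryl ring B on C2. It has no stereocentre, so the problem is one of regiochemistry on two electron-rich arenes. Ring A is fully substituted, with oxygen on C5, C6, C7 and C8 in the order OH, OMe, OH, OMe. C3 carries a methoxy group and ring B a 2',5'-dihydroxy-4'-methoxy pattern. The sensitive parts are the 2',5'-hydroquinone of ring B (air oxidation to the quinone), the pyranone (opened by strong nucleophilic base) and four free phenols that must stay distinct from four methyl ethers. The difficulty lies in ring A: it is not symmetric about the C4a–C8a bond (5-OH against 8-OMe, 6-OMe against 7-OH), so any route through a 2-hydroxyaryl ketone must tell apart the oxygens of a hexasubstituted benzene. The strategy rests on the C4a–C8a edge: two neighbouring ring A carbons, one bound to the acyl carbon C4 and one to the ring oxygen O1, flanked by the C5 oxygen and the C8 methoxy group. An aryne can take up such an ortho carbon/oxygen pair from a carboxylate in one event, and on a fully substituted ring the aryne has no other position to react at.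

## Retrosynthetic reasoning

Protecting groups. The last bonds cut are three O–benzyl bonds and one O–pivaloyl bond: target 26 comes from tribenzyl ether 25 by hydrogenolysis, and 25 from pivalate 24 by methanolysis. Benzyl on O7, O2' and O5' leaves under neutral conditions at the very end, when the oxidisable hydroquinone is unmasked. The pivalate stays on O5 until C3 is methylated, so that O5 cannot be methylated.

C3–O bond. 24 comes from 3-hydroxyflavone 23 by O-methylation, and 23 from flavone 21 through epoxide 22. The cut is made here because the ring C construction delivers C3 as a C–H. The C2=C3 bond of 21 is an enol ether double bond and should accept electrophilic oxygen. The forward step must oxidise this alkene and neither arene.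

Ring C, the key disconnection. In 21 the bonds O1–C8a, C4–C4a and O1–C2 are cut together. This leads to aryne 18, released from silyl triflate 11, and arylpropiolic acid 16, which reacts as its cesium salt 17. The cut gives two aromatic fragments of similar size and makes every bond between ring A and ring C at once. The forward reaction must put the carboxylate oxygen on the aryne carbon next to the methoxy group and the acyl carbon on the one next to the pivalate (carbanion 19, then phenoxide 20), and then close ring C by conjugate addition.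

Aryne precursor. 11 comes from phenol 10 by O-sulfonylation. 10 comes from bis(silyl ether) 6 by cutting the C–Si bond back to a C–Br bond (through 7, 8 and 9), and 6 comes from bromoresorcinol 5 and resorcinol 4. Resorcinol 4 is symmetric. Its two hydroxyls are told apart by the silyl migration itself: moving one silyl group from oxygen to carbon leaves exactly one phenoxide for acylation.

Resorcinol. The two C–OH bonds of 4 are cut to the C–Br bonds of dibromide 3, which comes from benzyl ether 2 and syringol 1. The hydroxyls of 4 sit ortho and para to the methoxy groups of 1, where electrophilic bromination of 2 is expected. The one ring hydrogen left in 4 is the position that later becomes C4a.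

Ring B fragment. The aryl–alkyne bond of 16 is cut to iodide 14 and propiolic acid 15. 14 comes from bis(benzyl ether) 13 and 2-methoxyhydroquinone 12. The iodine must go para to the methoxy group, the usual site of electrophilic attack on a 1,2,4-trialkoxybenzene.

## Alternatives that were turned down

Alternative 1: Ring A would not come from an arene. Cutting C4a–C8a unravels ring A into an open polyketide chain whose ester carbon is C8a, stored as the 4-hydroxy-2-pyrone A1. Forward, Mg(OMe)2 in methanol opens the lactone of A1, and the C4a methylene adds to the ester carbon in a Claisen condensation to give acylphloroglucinol chalcone A2. Oxidative closure of A2 would then make ring C.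
- For: the C3 methoxy group is present from the start, ring A of A2 is symmetric so either ortho hydroxyl closes to the same flavone, and O5 and O7 need no protecting group. On these three points it is stronger than the chosen route, which pays with a late C3 oxidation and a pivalate.
- Against: both methines between the carbonyls carry methoxy groups, so they are hindered and slow to enolise. The opened chain can re-close to a pyrone or fold by aldol instead of Claisen condensation, and without an enzyme nothing chooses among these. The α-methoxy enone is exposed to methoxide, and A1 needs a long linear assembly.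
- Comparison: the chosen strategy has one selectivity question in an established reaction type. This one has several, in a folding that is not established for such a chain, on a substrate that takes longer to make.

Alternative 2: Here ring B is built. Cutting C5'–C6', C1'–C2' and C2'–C3' leads to 2-ethynylchromone A3, the methoxy(1-methoxyvinyl)carbene complex A4 of the Cr(CO)5 fragment, and one CO ligand. The Dötz benzannulation would join them, with the terminal alkyne placing the chromone next to the CO-derived phenol. Oxidative work-up with (NH4)2Ce(NO3)6 would give quinone A5, whose reduction frees the 2',5'-hydroquinone.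
- For: ring B arrives with its para-dioxygen pattern and 4'-methoxy group in place and without protecting groups. The chosen route cannot match this; it needs two benzyl ethers on ring B.
- Against: A3 already holds rings A and C with all five oxygens, so the hexasubstituted ring A and its fusion to ring C must first be made by some other flavone synthesis, and the easy ring is built last. The alkyne of A3 is conjugated to the pyranone and electron-poor, the class that inserts least cleanly into chromium carbenes. A4 is a labile, doubly donor-substituted carbene used stoichiometrically, and the cerium oxidant may not spare the benzyl ethers and ring A.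
- Comparison: the chosen route makes ring B from a cheap hydroquinone in three steps and spends its key step on the ring A/ring C junction.

Alternative 3: Only the O1–C8a bond is cut, giving 1,3-diketone A6, in which ring A still has a hydrogen at C8a. Constant-current anodic oxidation of enolised A6 in hexafluoroisopropanol would join the enol oxygen to C8a by dehydrogenative C–O coupling and give flavone A7.
- For: C8a is the only C–H of ring A, so the site of closure is not in doubt; the C3 methoxy group is in the diketone from the start; and A6 follows from a Claisen-type acylation. On regiochemical certainty and on the C3 oxygen it is stronger than the chosen route.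
- Against: the outcome depends on which part of A6 is oxidised first (the enol, the tetraalkoxy ring A or the benzylic positions) and on the radical cation being trapped by oxygen and not by carbon. Ring B also has a C–H ortho to its acyl carbon (C6'), so closure in the opposite sense is possible and is only discouraged by the pivalates. The ring A half of A6 still needs the alternating benzyloxy/methoxy pattern on a pentasubstituted arene.
- Comparison: the chosen route replaces a choice among oxidation potentials by leaving groups that fix where the bonds form, at the cost of a longer preparation of 11.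

Key step: step 11

## Route

Step 1
Reactants: 1 2,6-dimethoxyphenol (syringol)
Product: 2 2-(benzyloxy)-1,3-dimethoxybenzene
Conditions: BnBr (1.2 equiv), K2CO3, DMF, 50 °C
Reagents that add atoms: benzyl bromide, BrCc1ccccc1
Why: Williamson etherification of an acidic phenol; the carbonate base is enough and no other nucleophilic site is present.

Step 2
Reactants: 2 2-(benzyloxy)-1,3-dimethoxybenzene
Product: 3 3-(benzyloxy)-1,5-dibromo-2,4-dimethoxybenzene
Conditions: NBS (2.2 equiv), MeCN, 0 to 40 °C, dark
Reagents that add atoms: N-bromosuccinimide, O=C1CCC(=O)N1Br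
Why: Electrophilic aromatic bromination; the central alkoxy group of a 1,2,3-trialkoxybenzene is twisted and activates little, so both brominations should go ortho/para to the outer methoxy groups. The C–H between the two bromines stays, and the benzyl phenyl ring is too electron-poor to compete.

Step 3
Reactants: 3 3-(benzyloxy)-1,5-dibromo-2,4-dimethoxybenzene
Product: 4 5-(benzyloxy)-4,6-dimethoxybenzene-1,3-diol
Conditions: Pd2(dba)3 (2 mol%), t-BuXPhos (8 mol%), KOH (6 equiv), 1,4-dioxane/H2O 1:1, 100 °C, Ar; then 1 M HCl
Reagents that add atoms: potassium hydroxide, [K+].[OH-]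
Why: Palladium-catalysed hydroxylation of aryl bromides (C–O cross-coupling with hydroxide on zerovalent palladium with a bulky biaryl phosphine). Each bromide has one ortho substituent only, and the methyl and benzyl ethers are inert to hot aqueous KOH.

Step 4
Reactants: 4 5-(benzyloxy)-4,6-dimethoxybenzene-1,3-diol
Product: 5 5-(benzyloxy)-2-bromo-4,6-dimethoxybenzene-1,3-diol
Conditions: NBS (1.0 equiv), CH2Cl2, −78 to −30 °C, dark
Reagents that add atoms: N-bromosuccinimide, O=C1CCC(=O)N1Br
Why: Electrophilic bromination at the only ring C–H, which is ortho to both hydroxyls. One equivalent at low temperature should keep oxidation of the electron-rich ring in check.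

Step 5
Reactants: 5 5-(benzyloxy)-2-bromo-4,6-dimethoxybenzene-1,3-diol
Product: 6 [5-(benzyloxy)-2-bromo-4,6-dimethoxy-1,3-phenylene]bis(oxy)bis(trimethylsilane)
Conditions: HMDS (3 equiv), THF, 65 °C; evaporate, use crude
Reagents that add atoms: hexamethyldisilazane, C[Si](C)(C)N[Si](C)(C)C
Why: O-silylation of both phenols; ammonia is the only by-product, so the moisture-sensitive bis(silyl ether) can be used after evaporation.

Step 6
Reactants: 6 [5-(benzyloxy)-2-bromo-4,6-dimethoxy-1,3-phenylene]bis(oxy)bis(trimethylsilane)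
Product: 10 5-(benzyloxy)-3-hydroxy-4,6-dimethoxy-2-(trimethylsilyl)phenyl 2,2-dimethylpropanoate, via aryllithium 7 (not isolated), via lithium phenoxide 8 (not isolated), via silyl ether 9 (not isolated)
Conditions: n-BuLi (1.05 equiv), THF, −78 °C; PivCl (1.2 equiv), −78 °C to rt; MeOH, citric acid (cat.), 0 °C
Reagents that add atoms: pivaloyl chloride, CC(C)(C)C(Cl)=O
Why: Bromine–lithium exchange followed by the retro-Brook rearrangement (anionic 1,3 O→C silyl shift) puts silicon on carbon and leaves one lithium phenoxide. That phenoxide is the only site PivCl can acylate, so the symmetric ring is desymmetrised without a statistical step. Mild methanolysis then removes the remaining O-silyl group while the C–Si bond and the pivalate stay.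

Step 7
Reactants: 10 5-(benzyloxy)-3-hydroxy-4,6-dimethoxy-2-(trimethylsilyl)phenyl 2,2-dimethylpropanoate
Product: 11 5-(benzyloxy)-4,6-dimethoxy-3-(pivaloyloxy)-2-(trimethylsilyl)phenyl trifluoromethanesulfonate
Conditions: Tf2O (1.2 equiv), pyridine, CH2Cl2, −20 to 0 °C
Reagents that add atoms: trifluoromethanesulfonic anhydride, O=S(=O)(OS(=O)(=O)C(F)(F)F)C(F)(F)F
Why: O-sulfonylation of the remaining hindered phenol, the usual last step to a 2-silylaryl triflate. The triflate is introduced last so that no free phenoxide sits next to the silyl triflate unit.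

Step 8
Reactants: 12 2-methoxybenzene-1,4-diol (2-methoxyhydroquinone)
Product: 13 1,4-bis(benzyloxy)-2-methoxybenzene
Conditions: BnBr (2.4 equiv), K2CO3, DMF, 60 °C, N2
Reagents that add atoms: benzyl bromide, BrCc1ccccc1
Why: Double Williamson etherification; inert atmosphere protects the hydroquinone from air oxidation under base.

Step 9
Reactants: 13 1,4-bis(benzyloxy)-2-methoxybenzene
Product: 14 1,4-bis(benzyloxy)-2-iodo-5-methoxybenzene
Conditions: NIS (1.05 equiv), TFA (10 mol%), MeCN, 0 °C to rt
Reagents that add atoms: N-iodosuccinimide, O=C1CCC(=O)N1I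
Why: Electrophilic aromatic iodination; in a 1,2,4-trialkoxybenzene attack goes para to the 2-alkoxy group (here the methoxy group), and the position between two alkoxy groups is more hindered.

Step 10
Reactants: 14 1,4-bis(benzyloxy)-2-iodo-5-methoxybenzene; 15 propiolic acid
Product: 16 3-[2,5-bis(benzyloxy)-4-methoxyphenyl]prop-2-ynoic acid
Conditions: Pd(PPh3)4 (5 mol%), DBU (2.4 equiv), DMSO, 30 °C; then cold 1 M HCl
Reagents that add atoms: none
Why: Copper-free Sonogashira-type coupling of an aryl iodide with propiolic acid as its amidinium carboxylate. Leaving copper out and staying near room temperature suppresses decarboxylation of the product.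

Step 11
Reactants: 11 5-(benzyloxy)-4,6-dimethoxy-3-(pivaloyloxy)-2-(trimethylsilyl)phenyl trifluoromethanesulfonate (1.5 equiv); 16 3-[2,5-bis(benzyloxy)-4-methoxyphenyl]prop-2-ynoic acid
Product: 21 7-(benzyloxy)-2-[2,5-bis(benzyloxy)-4-methoxyphenyl]-6,8-dimethoxy-4-oxo-4H-chromen-5-yl 2,2-dimethylpropanoate, via cesium arylpropiolate 17 (not isolated), via aryne 18 (not isolated), via aryl carbanion 19 (not isolated), via acylphenoxide 20 (not isolated)
Conditions: CsF (4 equiv), THF, 110–125 °C, sealed tube
Reagents that add atoms: none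
Why: CsF converts 16 into carboxylate 17 and attacks silicon of 11; loss of triflate gives aryne 18 between the future C4a and C8a. The carboxylate oxygen of 17 must add at the aryne carbon next to the methoxy group (C8a), which puts the carbanion of 19 next to the pivalate. Pivaloyloxy is both the stronger inductive acceptor and the larger group, so it should direct the nucleophile to the distal carbon and stabilise the adjacent carbanion. The carbanion then attacks the neighbouring ynoate carbonyl through a four-membered transition state, and C–O cleavage gives o-acyl phenoxide 20, a net insertion of the aryne into the C–O bond. The tert-butyl group shields the pivalate carbonyl from the same attack. Phenoxide 20 closes ring C by 6-endo-dig oxa-Michael addition to the ynone β-carbon, the polarity-matched mode, and bifluoride formed from the acid proton protonates C3. The closest known reaction type is the fluoride-induced insertion of arynes into the C–O bond of carboxylic acids to give o-hydroxyaryl ketones, including arylpropiolic acids to flavones. No stereocentre is formed; the step needs regioselectivity at the aryne and chemoselectivity between two ester carbonyls.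

Step 12
Reactants: 21 7-(benzyloxy)-2-[2,5-bis(benzyloxy)-4-methoxyphenyl]-6,8-dimethoxy-4-oxo-4H-chromen-5-yl 2,2-dimethylpropanoate
Product: 23 7-(benzyloxy)-2-[2,5-bis(benzyloxy)-4-methoxyphenyl]-3-hydroxy-6,8-dimethoxy-4-oxo-4H-chromen-5-yl 2,2-dimethylpropanoate, via epoxide 22 (not isolated)
Conditions: DMDO (acetone solution, 3 equiv), CH2Cl2, 0 °C; then p-TsOH·H2O (0.2 equiv), CH2Cl2, rt
Reagents that add atoms: dimethyldioxirane, CC1(C)OO1
Why: Electrophilic epoxidation of the enol-ether-like C2=C3 bond under neutral conditions gives racemic cis-fused epoxide 22. Acid opens it at C2 to the O1-stabilised cation, and loss of H3 restores the pyranone with OH on C3, so the two transient stereocentres disappear.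

Step 13
Reactants: 23 7-(benzyloxy)-2-[2,5-bis(benzyloxy)-4-methoxyphenyl]-3-hydroxy-6,8-dimethoxy-4-oxo-4H-chromen-5-yl 2,2-dimethylpropanoate
Product: 24 7-(benzyloxy)-2-[2,5-bis(benzyloxy)-4-methoxyphenyl]-3,6,8-trimethoxy-4-oxo-4H-chromen-5-yl 2,2-dimethylpropanoate
Conditions: MeI (3 equiv), K2CO3, acetone, rt
Reagents that add atoms: iodomethane, CI
Why: Williamson methylation of the acidic enolic 3-hydroxyl, the only free hydroxyl; aprotic conditions leave the pivalate on O5.

Step 14
Reactants: 24 7-(benzyloxy)-2-[2,5-bis(benzyloxy)-4-methoxyphenyl]-3,6,8-trimethoxy-4-oxo-4H-chromen-5-yl 2,2-dimethylpropanoate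
Product: 25 7-(benzyloxy)-2-[2,5-bis(benzyloxy)-4-methoxyphenyl]-5-hydroxy-3,6,8-trimethoxy-4H-chromen-4-one
Conditions: K2CO3 (2 equiv), MeOH/THF 2:1, rt to 40 °C; then dilute HCl
Reagents that add atoms: none
Why: Base-catalysed transesterification (methanolysis) of an aryl ester; the leaving phenoxide is stabilised by the peri carbonyl, and benzyl and methyl ethers are untouched.

Step 15
Reactants: 25 7-(benzyloxy)-2-[2,5-bis(benzyloxy)-4-methoxyphenyl]-5-hydroxy-3,6,8-trimethoxy-4H-chromen-4-one
Product: 26 5,7-dihydroxy-2-(2,5-dihydroxy-4-methoxyphenyl)-3,6,8-trimethoxy-4H-chromen-4-one (target)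
Conditions: H2 (1 atm), 10% Pd/C, EtOAc/MeOH 1:1, rt; filter under Ar
Reagents that add atoms: none
Why: Hydrogenolysis of three aryl benzyl ethers; the tetrasubstituted C2=C3 bond of the pyranone and the methyl ethers should survive. Air is excluded during filtration to protect the 2',5'-hydroquinone.

## Compound list

1 | 2,6-dimethoxyphenol (syringol) | COc1cccc(OC)c1O | starting material
2 | 2-(benzyloxy)-1,3-dimethoxybenzene | COc1cccc(OC)c1OCc1ccccc1 | intermediate
3 | 3-(benzyloxy)-1,5-dibromo-2,4-dimethoxybenzene | COc1c(Br)cc(Br)c(OC)c1OCc1ccccc1 | intermediate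
4 | 5-(benzyloxy)-4,6-dimethoxybenzene-1,3-diol | COc1c(O)cc(O)c(OC)c1OCc1ccccc1 | intermediate
5 | 5-(benzyloxy)-2-bromo-4,6-dimethoxybenzene-1,3-diol | COc1c(O)c(Br)c(O)c(OC)c1OCc1ccccc1 | intermediate
6 | [5-(benzyloxy)-2-bromo-4,6-dimethoxy-1,3-phenylene]bis(oxy)bis(trimethylsilane) | COc1c(O[Si](C)(C)C)c(Br)c(O[Si](C)(C)C)c(OC)c1OCc1ccccc1 | intermediate
7 | {4-(benzyloxy)-3,5-dimethoxy-2,6-bis[(trimethylsilyl)oxy]phenyl}lithium | COc1c(O[Si](C)(C)C)c([Li])c(O[Si](C)(C)C)c(OC)c1OCc1ccccc1 | intermediate (not isolated)
8 | lithium 3-(benzyloxy)-2,4-dimethoxy-6-(trimethylsilyl)-5-[(trimethylsilyl)oxy]phenolate | COc1c([O-])c([Si](C)(C)C)c(O[Si](C)(C)C)c(OC)c1OCc1ccccc1.[Li+] | intermediate (not isolated)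
9 | 5-(benzyloxy)-4,6-dimethoxy-2-(trimethylsilyl)-3-[(trimethylsilyl)oxy]phenyl 2,2-dimethylpropanoate | COc1c(OC(=O)C(C)(C)C)c([Si](C)(C)C)c(O[Si](C)(C)C)c(OC)c1OCc1ccccc1 | intermediate (not isolated)
10 | 5-(benzyloxy)-3-hydroxy-4,6-dimethoxy-2-(trimethylsilyl)phenyl 2,2-dimethylpropanoate | COc1c(OC(=O)C(C)(C)C)c([Si](C)(C)C)c(O)c(OC)c1OCc1ccccc1 | intermediate
11 | 5-(benzyloxy)-4,6-dimethoxy-3-(pivaloyloxy)-2-(trimethylsilyl)phenyl trifluoromethanesulfonate | C[Si](C)(C)c1c(OS(=O)(=O)C(F)(F)F)c(OC)c(OCc2ccccc2)c(OC)c1OC(=O)C(C)(C)C | intermediate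
12 | 2-methoxybenzene-1,4-diol (2-methoxyhydroquinone) | COc1cc(O)ccc1O | starting material
13 | 1,4-bis(benzyloxy)-2-methoxybenzene | COc1cc(OCc2ccccc2)ccc1OCc1ccccc1 | intermediate
14 | 1,4-bis(benzyloxy)-2-iodo-5-methoxybenzene | COc1cc(OCc2ccccc2)c(I)cc1OCc1ccccc1 | intermediate
15 | propiolic acid | OC(=O)C#C | starting material
16 | 3-[2,5-bis(benzyloxy)-4-methoxyphenyl]prop-2-ynoic acid | OC(=O)C#Cc1cc(OCc2ccccc2)c(OC)cc1OCc1ccccc1 | intermediate
17 | cesium 3-[2,5-bis(benzyloxy)-4-methoxyphenyl]prop-2-ynoate | [Cs+].[O-]C(=O)C#Cc1cc(OCc2ccccc2)c(OC)cc1OCc1ccccc1 | intermediate (not isolated)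
18 | 3-(benzyloxy)-2,4-dimethoxy-5,6-didehydrophenyl 2,2-dimethylpropanoate (aryne) | C1(OC(=O)C(C)(C)C)=C(OC)C(OCc2ccccc2)=C(OC)C#C1 | intermediate (not isolated)
19 | cesium 4-(benzyloxy)-2-({3-[2,5-bis(benzyloxy)-4-methoxyphenyl]prop-2-ynoyl}oxy)-3,5-dimethoxy-6-(pivaloyloxy)benzen-1-ide | CC(C)(C)C(=O)Oc1[c-]c(OC(=O)C#Cc2cc(OCc3ccccc3)c(OC)cc2OCc2ccccc2)c(OC)c(OCc2ccccc2)c1OC.[Cs+] | intermediate (not isolated)
20 | cesium 3-(benzyloxy)-6-{3-[2,5-bis(benzyloxy)-4-methoxyphenyl]prop-2-ynoyl}-2,4-dimethoxy-5-(pivaloyloxy)phenolate | [Cs+].[O-]c1c(OC)c(OCc2ccccc2)c(OC)c(OC(=O)C(C)(C)C)c1C(=O)C#Cc1cc(OCc2ccccc2)c(OC)cc1OCc1ccccc1 | intermediate (not isolated)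
21 | 7-(benzyloxy)-2-[2,5-bis(benzyloxy)-4-methoxyphenyl]-6,8-dimethoxy-4-oxo-4H-chromen-5-yl 2,2-dimethylpropanoate | COc1cc(OCc2ccccc2)c(-c2cc(=O)c3c(OC(=O)C(C)(C)C)c(OC)c(OCc4ccccc4)c(OC)c3o2)cc1OCc1ccccc1 | intermediate
22 | 7-(benzyloxy)-2-[2,5-bis(benzyloxy)-4-methoxyphenyl]-2,3-epoxy-6,8-dimethoxy-4-oxo-2,3-dihydro-4H-chromen-5-yl 2,2-dimethylpropanoate (racemic, oxirane cis-fused to ring C; one enantiomer written) | O=C1[C@@H]2O[C@]2(c2cc(OCc3ccccc3)c(OC)cc2OCc2ccccc2)Oc2c(OC)c(OCc3ccccc3)c(OC)c(OC(=O)C(C)(C)C)c12 | intermediate (not isolated)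
23 | 7-(benzyloxy)-2-[2,5-bis(benzyloxy)-4-methoxyphenyl]-3-hydroxy-6,8-dimethoxy-4-oxo-4H-chromen-5-yl 2,2-dimethylpropanoate | COc1cc(OCc2ccccc2)c(-c2oc3c(OC)c(OCc4ccccc4)c(OC)c(OC(=O)C(C)(C)C)c3c(=O)c2O)cc1OCc1ccccc1 | intermediate
24 | 7-(benzyloxy)-2-[2,5-bis(benzyloxy)-4-methoxyphenyl]-3,6,8-trimethoxy-4-oxo-4H-chromen-5-yl 2,2-dimethylpropanoate | COc1cc(OCc2ccccc2)c(-c2oc3c(OC)c(OCc4ccccc4)c(OC)c(OC(=O)C(C)(C)C)c3c(=O)c2OC)cc1OCc1ccccc1 | intermediate
25 | 7-(benzyloxy)-2-[2,5-bis(benzyloxy)-4-methoxyphenyl]-5-hydroxy-3,6,8-trimethoxy-4H-chromen-4-one | COc1cc(OCc2ccccc2)c(-c2oc3c(OC)c(OCc4ccccc4)c(OC)c(O)c3c(=O)c2OC)cc1OCc1ccccc1 | intermediate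
26 | 5,7-dihydroxy-2-(2,5-dihydroxy-4-methoxyphenyl)-3,6,8-trimethoxy-4H-chromen-4-one | COc1cc(O)c(-c2oc3c(OC)c(O)c(OC)c(O)c3c(=O)c2OC)cc1O | target

## Step count and least certain steps

Total: 15 steps. Longest linear sequence: 12 steps (steps 1–7 and 11–15); the ring B branch has 3 steps (8–10).

**Step 11 (key step).**
- Risk: addition of the carboxylate at the aryne carbon next to the pivalate, because the inductive and steric bias of pivaloyloxy over methoxy is modest; this would place the acyl group on the wrong carbon.
- Further risks: protonation of the aryl anion before acyl transfer, pivaloyl transfer to the carbanion, fluoride cleavage of the pivalate, and decarboxylation of the propiolate at the temperature needed.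
- Fallback: a 2,6-dihydroxyaryl ynone route, in which both ortho oxygens are equivalent and the regiochemical question disappears. It sets out from 5 and 16 and returns at 21. MOMCl/iPr2NEt converts 5 into 5-(benzyloxy)-2-bromo-4,6-dimethoxy-1,3-bis(methoxymethoxy)benzene F1. EDC and MeNHOMe·HCl convert 16 into 3-[2,5-bis(benzyloxy)-4-methoxyphenyl]-N-methoxy-N-methylprop-2-ynamide F2. Bromine–lithium exchange on F1 (n-BuLi, THF, −78 °C) and acylation by F2 should give 1-[4-(benzyloxy)-3,5-dimethoxy-2,6-bis(methoxymethoxy)phenyl]-3-[2,5-bis(benzyloxy)-4-methoxyphenyl]prop-2-yn-1-one F3. HCl in MeOH removes both acetals to give 1-[4-(benzyloxy)-2,6-dihydroxy-3,5-dimethoxyphenyl]-3-[2,5-bis(benzyloxy)-4-methoxyphenyl]prop-2-yn-1-one F4. K2CO3 in acetone closes this 6-endo-dig to 7-(benzyloxy)-2-[2,5-bis(benzyloxy)-4-methoxyphenyl]-5-hydroxy-6,8-dimethoxy-4H-chromen-4-one F5, and PivCl/Et3N/DMAP gives 21.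

**Step 6.**
- Risk: butyl attack at an O–Si bond in place of bromine–lithium exchange; silyl exchange between phenoxide and silyl ether before acylation, which would spoil the desymmetrisation; slow acylation of the hindered phenoxide; and protodesilylation of the electron-rich aryl silane on work-up.
- Fallback: directed ortho-metalation in place of exchange and silyl migration, setting out from 4 (steps 4 and 5 are then not needed) and returning at 10. Isopropyl isocyanate with Et3N (cat.) converts 4 into 5-(benzyloxy)-4,6-dimethoxy-1,3-phenylene bis(propan-2-ylcarbamate) F6. N-silylation in the flask (TMSOTf, TMEDA), lithiation with n-BuLi at the C–H between the two carbamates and a TMSCl quench should give 5-(benzyloxy)-4,6-dimethoxy-2-(trimethylsilyl)-1,3-phenylene bis(propan-2-ylcarbamate) F7. Et2NH/DBU in MeCN at 40 °C removes both carbamates to give 5-(benzyloxy)-4,6-dimethoxy-2-(trimethylsilyl)benzene-1,3-diol F8. One equivalent of PivCl with Et3N at −40 °C acylates one of the two equivalent hydroxyls to give 10; recovered diol and bis-ester are recycled.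

**Step 3.**
- Risk: incomplete second C–O coupling, reductive loss of bromine, diaryl ether formation, and air oxidation of the resorcinolate in hot base.
- Fallback: C–B bonds in place of direct C–O coupling, from 3 back to 4. Double Miyaura borylation (B2pin2, Pd(dppf)Cl2, KOAc, dioxane, 90 °C) gives 2,2'-[5-(benzyloxy)-4,6-dimethoxy-1,3-phenylene]bis(4,4,5,5-tetramethyl-1,3,2-dioxaborolane) F9. Oxidation with NaBO3·4H2O in THF/water at room temperature gives 4.

**Step 12.**
- Risk: slow epoxidation of the hindered, carbonyl-conjugated alkene, so that oxidation of the benzylic C–H bonds or of the electron-rich ring B by the dioxirane competes.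
- Fallback: C3 metalation in place of alkene oxidation, from 21 back to 23. LDA in THF at −78 °C with B(OiPr)3 present as a trap should give dipropan-2-yl {7-(benzyloxy)-2-[2,5-bis(benzyloxy)-4-methoxyphenyl]-5-[(2,2-dimethylpropanoyl)oxy]-6,8-dimethoxy-4-oxo-4H-chromen-3-yl}boronate F10. H2O2/AcOH oxidises this to 23. Trapping in the flask is meant to outrun acyl transfer from O5 to C3.

**Step 10.**
- Risk: decarboxylation of the electron-rich arylpropiolic acid under the coupling conditions, and slow oxidative addition to the ortho-alkoxy, electron-rich iodide.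
- Fallback: two separate C–C bond formations, from 14 back to 16. Sonogashira coupling with trimethylsilylacetylene (Pd(PPh3)2Cl2, CuI, Et3N, THF) gives {[2,5-bis(benzyloxy)-4-methoxyphenyl]ethynyl}trimethylsilane F11. K2CO3/MeOH gives 1,4-bis(benzyloxy)-2-ethynyl-5-methoxybenzene F12. Deprotonation with n-BuLi at −78 °C and carboxylation with CO2 give 16.

## Further compounds

F1 | step 11 | 5-(benzyloxy)-2-bromo-4,6-dimethoxy-1,3-bis(methoxymethoxy)benzene | COCOc1c(Br)c(OCOC)c(OC)c(OCc2ccccc2)c1OC
F2 | step 11 | 3-[2,5-bis(benzyloxy)-4-methoxyphenyl]-N-methoxy-N-methylprop-2-ynamide | CON(C)C(=O)C#Cc1cc(OCc2ccccc2)c(OC)cc1OCc1ccccc1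
F3 | step 11 | 1-[4-(benzyloxy)-3,5-dimethoxy-2,6-bis(methoxymethoxy)phenyl]-3-[2,5-bis(benzyloxy)-4-methoxyphenyl]prop-2-yn-1-one | COCOc1c(OC)c(OCc2ccccc2)c(OC)c(OCOC)c1C(=O)C#Cc1cc(OCc2ccccc2)c(OC)cc1OCc1ccccc1
F4 | step 11 | 1-[4-(benzyloxy)-2,6-dihydroxy-3,5-dimethoxyphenyl]-3-[2,5-bis(benzyloxy)-4-methoxyphenyl]prop-2-yn-1-one | COc1c(O)c(C(=O)C#Cc2cc(OCc3ccccc3)c(OC)cc2OCc2ccccc2)c(O)c(OC)c1OCc1ccccc1
F5 | step 11 | 7-(benzyloxy)-2-[2,5-bis(benzyloxy)-4-methoxyphenyl]-5-hydroxy-6,8-dimethoxy-4H-chromen-4-one | COc1cc(OCc2ccccc2)c(-c2cc(=O)c3c(O)c(OC)c(OCc4ccccc4)c(OC)c3o2)cc1OCc1ccccc1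
F6 | step 6 | 5-(benzyloxy)-4,6-dimethoxy-1,3-phenylene bis(propan-2-ylcarbamate) | CC(C)NC(=O)Oc1cc(OC(=O)NC(C)C)c(OC)c(OCc2ccccc2)c1OC
F7 | step 6 | 5-(benzyloxy)-4,6-dimethoxy-2-(trimethylsilyl)-1,3-phenylene bis(propan-2-ylcarbamate) | CC(C)NC(=O)Oc1c([Si](C)(C)C)c(OC(=O)NC(C)C)c(OC)c(OCc2ccccc2)c1OC
F8 | step 6 | 5-(benzyloxy)-4,6-dimethoxy-2-(trimethylsilyl)benzene-1,3-diol | COc1c(O)c([Si](C)(C)C)c(O)c(OC)c1OCc1ccccc1
F9 | step 3 | 2,2'-[5-(benzyloxy)-4,6-dimethoxy-1,3-phenylene]bis(4,4,5,5-tetramethyl-1,3,2-dioxaborolane) | COc1c(B2OC(C)(C)C(C)(C)O2)cc(B2OC(C)(C)C(C)(C)O2)c(OC)c1OCc1ccccc1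
F10 | step 12 | dipropan-2-yl {7-(benzyloxy)-2-[2,5-bis(benzyloxy)-4-methoxyphenyl]-5-[(2,2-dimethylpropanoyl)oxy]-6,8-dimethoxy-4-oxo-4H-chromen-3-yl}boronate | CC(C)OB(OC(C)C)c1c(-c2cc(OCc3ccccc3)c(OC)cc2OCc2ccccc2)oc2c(OC)c(OCc3ccccc3)c(OC)c(OC(=O)C(C)(C)C)c2c1=O
F11 | step 10 | {[2,5-bis(benzyloxy)-4-methoxyphenyl]ethynyl}trimethylsilane | COc1cc(OCc2ccccc2)c(C#C[Si](C)(C)C)cc1OCc1ccccc1
F12 | step 10 | 1,4-bis(benzyloxy)-2-ethynyl-5-methoxybenzene | COc1cc(OCc2ccccc2)c(C#C)cc1OCc1ccccc1
A1 | alternative 1 | 6-{(Z)-4-[2,5-bis(benzyloxy)-4-methoxyphenyl]-3-methoxy-2-oxobut-3-en-1-yl}-4-hydroxy-3,5-dimethoxy-2H-pyran-2-one | COC1=C(O)C(OC)=C(CC(=O)/C(OC)=C/c2cc(OCc3ccccc3)c(OC)cc2OCc2ccccc2)OC1=O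
A2 | alternative 1 | (Z)-3-[2,5-bis(benzyloxy)-4-methoxyphenyl]-2-methoxy-1-(2,4,6-trihydroxy-3,5-dimethoxyphenyl)prop-2-en-1-one | COc1c(O)c(OC)c(O)c(C(=O)/C(OC)=C/c2cc(OCc3ccccc3)c(OC)cc2OCc2ccccc2)c1O
A3 | alternative 2 | 5,7-bis(benzyloxy)-2-ethynyl-3,6,8-trimethoxy-4H-chromen-4-one | C#Cc1oc2c(OC)c(OCc3ccccc3)c(OC)c(OCc3ccccc3)c2c(=O)c1OC
A4 | alternative 2 | pentacarbonyl[methoxy(1-methoxyvinyl)carbene]chromium | COC(=C)C(OC)=[Cr](=C=O)(=C=O)(=C=O)(=C=O)=C=O
A5 | alternative 2 | 2-[5,7-bis(benzyloxy)-3,6,8-trimethoxy-4-oxo-4H-chromen-2-yl]-5-methoxy-1,4-benzoquinone | COC1=CC(=O)C(=CC1=O)c1oc2c(OC)c(OCc3ccccc3)c(OC)c(OCc3ccccc3)c2c(=O)c1OC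
A6 | alternative 3 | 2-{3-[2,4-bis(benzyloxy)-3,5-dimethoxyphenyl]-2-methoxy-3-oxopropanoyl}-5-methoxy-1,4-phenylene bis(2,2-dimethylpropanoate) | COc1cc(C(=O)C(OC)C(=O)c2cc(OC(=O)C(C)(C)C)c(OC)cc2OC(=O)C(C)(C)C)c(OCc2ccccc2)c(OC)c1OCc1ccccc1
A7 | alternative 3 | 2-[5,7-bis(benzyloxy)-3,6,8-trimethoxy-4-oxo-4H-chromen-2-yl]-5-methoxy-1,4-phenylene bis(2,2-dimethylpropanoate) | COc1cc(OC(=O)C(C)(C)C)c(-c2oc3c(OC)c(OCc4ccccc4)c(OC)c(OCc4ccccc4)c3c(=O)c2OC)cc1OC(=O)C(C)(C)C
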